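**Strategy**

Numbering: labdane (C1–C20) for the decalin half, primed caryophyllane for the other half. The target is cut at C6'–C7' of the nine-membered ring (C1'–C9'), the ring bond allylic to the exocyclic methylene on C8'. This 1,1-disubstituted alkene flanked by the ring CH2 C7' is exploited by an intramolecular Hosomi–Sakurai allylation, which forms C6'–C7', closes the nine-membered ring and installs C8'=CH2 in one operation. Its precursor 35 carries a formyl group (C6') on cyclohexene carbon C5' and a CH2=C(CH2SiMe3) unit on cyclobutane carbon C9', the two halves being joined beforehand at C3'–C4' by alkylation of a lactone enolate; the cyclohexene comes from an auxiliary-controlled Diels–Alder reaction.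

Key step: step 19

Assumption: 1, 5 and 8 are taken as purchasable catalogue compounds; C12' is the carboxyl carbon on C4', C13' the methylene carbon on C8', and C11–C16 are the labdane side-chain carbons that end up in the cyclohexene.

**Decalin–cyclohexene half**

Step 1
Reactants: 1 trans-communic acid
Product: 2 methyl trans-communate
Conditions: MeI, K2CO3, DMF, rt
Reagents that add atoms: iodomethane, CI
Why: Esterification by SN2 O-alkylation of the carboxylate should work at the hindered axial C19 acid because the new bond is made at the methyl carbon and not at the carbonyl, and no stereocentre is touched.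

Step 2
Reactants: 2 methyl trans-communate
Product: 4 decalin aldehyde (C12 formyl), via diol 3 (not isolated)
Conditions: OsO4 (2 mol %), NaIO4, 2,6-lutidine, dioxane–H2O (3:1), 0 °C to rt
Reagents that add atoms: sodium periodate, [Na+].[O-]I(=O)(=O)=O
Why: Lemieux–Johnson oxidative cleavage (catalytic dihydroxylation, then periodate glycol scission) should start at the trisubstituted, most electron-rich C12=C13 bond rather than at the vinyl group or the hindered C8=C17 methylene, and is stopped once 2 is consumed, C9 being untouched.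

Step 3
Reactants: 4 decalin aldehyde; 5 3-(triphenylphosphoranylidene)butan-2-one
Product: 6 (12E)-enone
Conditions: toluene, 90 °C
Reagents that add atoms: 3-(triphenylphosphoranylidene)butan-2-one (5), CC(=O)C(C)=P(c1ccccc1)(c1ccccc1)c1ccccc1
Why: Wittig olefination with the stabilised α-methyl acyl ylide should give the trisubstituted enone with C11 trans to the carbonyl (E), the usual outcome for stabilised ylides.

Step 4
Reactants: 6 (12E)-enone
Product: 7 2-silyloxy diene
Conditions: TBSOTf, Et3N, CH2Cl2, 0 °C
Reagents that add atoms: tert-butyldimethylsilyl trifluoromethanesulfonate, CC(C)(C)[Si](C)(C)OS(=O)(=O)C(F)(F)F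
Why: Silyl enol ether formation by soft enolisation at the only α-CH3 of the methyl ketone gives the cross-conjugated 2-silyloxy diene with the C12=C13 geometry retained.

Step 5
Reactants: 7 2-silyloxy diene; 8 (5S)-5-(d-menthyloxy)furan-2(5H)-one
Product: 9 Diels–Alder adduct (cis-fused lactone acetal)
Conditions: toluene, BHT (trace), 110 °C, sealed tube
Reagents that add atoms: (5S)-5-(d-menthyloxy)furan-2(5H)-one (8), O=C1O[C@H](O[C@H]2C[C@@H](C)CC[C@@H]2C(C)C)C=C1
Why: In this thermal Diels–Alder reaction the silyloxy group makes C15 the nucleophilic diene terminus, so C15 bonds to the butenolide β-carbon (C5') and C12 to the α-carbon (C4'), the diene adds to the face anti to the menthyloxy group (absolute control of C4', C5' and C12), and the endo transition state places C11 cis to the lactone.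

Step 6
Reactants: 9 Diels–Alder adduct
Product: 11 enol triflate, via cesium enolate 10 (not isolated)
Conditions: CsF, PhNTf2, DME, rt
Reagents that add atoms: N-phenylbis(trifluoromethanesulfonimide), O=S(=O)(N(c1ccccc1)S(=O)(=O)C(F)(F)F)C(F)(F)F
Why: Enol triflate formation from a silyl enol ether: fluoride releases the regiodefined tetrasubstituted enolate, which is O-sulfonylated before it can equilibrate, so the double bond stays at C13=C14.

Step 7
Reactants: 11 enol triflate
Product: 12 cyclohexene lactone acetal
Conditions: Pd(OAc)2 (5 mol %), PPh3, n-Bu3N, HCO2H, DMF, 60 °C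
Reagents that add atoms: none
Why: Palladium-catalysed formate reduction of the enol triflate (oxidative addition to zerovalent palladium, formate-to-hydride exchange with loss of CO2, reductive elimination) replaces the triflate by hydrogen without moving the C13=C14 bond or touching a stereocentre.

Step 8
Reactants: 12 cyclohexene lactone acetal
Product: 15 cis-fused γ-lactone, via sodium formyl carboxylate 13 (not isolated), via sodium hydroxy carboxylate 14 (not isolated)
Conditions: NaBH4, 1 M aq NaOH, THF–MeOH, 0 °C to rt; then 2 M HCl to pH 2, rt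
Reagents that add atoms: none
Why: Hydroxide opens the acyl acetal (pseudo-ester hydrolysis), the released aldehyde is reduced at once by borohydride before C5' can epimerise, and acidification closes the cis-fused γ-lactone (lactonisation) with C4', C5' and C12 retained, the auxiliary leaving as menthol and the hindered C19 ester staying intact.

**Cyclobutane fragment**

Step 9
Reactants: 16 (−)-caryophyllene oxide
Product: 18 kobusone, via ozonide 17 (not isolated)
Conditions: O3, CH2Cl2, −78 °C; then PPh3, −78 °C to rt
Reagents that add atoms: ozone, [O-][O+]=O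
Why: Ozonolysis of the exocyclic 1,1-disubstituted alkene with reductive work-up gives the C8 ketone, the epoxide serving as a mask for the ring olefin and the cyclobutane centres staying untouched.

Step 10
Reactants: 18 kobusone
Product: 20 trimethylsilyl enol ether (C7=C8), via lithium enolate 19 (not isolated)
Conditions: LiN(i-Pr)2, Me3SiCl, THF, −78 °C
Reagents that add atoms: chlorotrimethylsilane, C[Si](C)(C)Cl
Why: Kinetic enolate formation at the C7 methylene (not at the hindered cyclobutane methine C9) with in situ O-silylation should be regioselective at −78 °C, where transannular attack on the epoxide should not compete.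

Step 11
Reactants: 20 trimethylsilyl enol ether
Product: 23 cyclobutane keto acid, via ozonide 21 (not isolated), via epoxy aldehyde acid 22 (not isolated)
Conditions: O3, CH2Cl2, −78 °C; PPh3; then H5IO6, THF–H2O, 0 °C to rt
Reagents that add atoms: ozone, [O-][O+]=O; water, O
Why: Ozonolysis of the silyl enol ether cleaves C7–C8 to the C8 carboxylic acid, and periodic acid then hydrates and cleaves the epoxide (glycol scission) to the C4 methyl ketone with loss of C5–C7 as malonaldehyde, the trans-cyclobutane being the stable arrangement at C9.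

Step 12
Reactants: 23 cyclobutane keto acid
Product: 24 keto methyl ester
Conditions: MeI, K2CO3, DMF, rt
Reagents that add atoms: iodomethane, CI
Why: Esterification by SN2 O-alkylation of the carboxylate gives the methyl ester needed for the later double addition without affecting the ketone or the ring stereocentres.

Step 13
Reactants: 24 keto methyl ester
Product: 25 acetoxy ester
Conditions: mCPBA, CF3CO2H (cat.), CH2Cl2, rt
Reagents that add atoms: 3-chloroperoxybenzoic acid, OOC(=O)c1cccc(Cl)c1
Why: In this Baeyer–Villiger oxidation of a methyl ketone the primary alkyl group migrates in preference to methyl, which puts the oxygen on C3' and leaves the ester and the stereocentres unchanged.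

Step 14
Reactants: 25 acetoxy ester; 26 (trimethylsilyl)methylmagnesium chloride
Product: 28 hydroxy allylsilane, via bis(silylmethyl) carbinol 27 (not isolated)
Conditions: Me3SiCH2MgCl (6 equiv), CeCl3, THF, −78 °C to rt; aq NH4Cl; then SiO2, CH2Cl2, rt
Reagents that add atoms: (trimethylsilyl)methylmagnesium chloride (26), C[Si](C)(C)C[Mg]Cl
Why: Cerium-mediated double addition of the silylmethyl Grignard reagent to the ester gives the bis(β-silyl) carbinol without enolising C9', silica gel then triggers Peterson olefination to the 2-substituted allylsilane, and the same reagent cleaves the acetate to free the C3' alcohol.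

Step 15
Reactants: 28 hydroxy allylsilane
Product: 30 iodide allylsilane, via mesylate 29 (not isolated)
Conditions: MsCl, Et3N, CH2Cl2, 0 °C; then NaI, acetone, 55 °C
Reagents that add atoms: sodium iodide, [Na+].[I-]
Why: Sulfonylation followed by Finkelstein displacement (SN2) gives the primary iodide without electrophilic halogen or acid, which the allylsilane would not tolerate.

**Union, key step and endgame**

Step 16
Reactants: 15 cis-fused γ-lactone; 30 iodide allylsilane
Product: 32 alkylated lactone, via lithium enolate 31 (not isolated)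
Conditions: LiN(i-Pr)2, THF, −78 °C; then 30, HMPA, −78 to −30 °C
Reagents that add atoms: iodide allylsilane (30), ICC[C@@H]1[C@H](CC1(C)C)C(=C)C[Si](C)(C)C
Why: Enolate alkylation (SN2) of the ring-fusion lactone enolate with the unbranched primary iodide creates the quaternary centre C4', the electrophile entering from the face that carries the C5' and C12 hydrogens, anti to the C5'–C15 bond and to C11, so the cis ring fusion is kept and C3' ends trans to both C6' and C11.

Step 17
Reactants: 32 alkylated lactone
Product: 34 hydroxy dimethyl ester, via potassium carboxylate 33 (not isolated)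
Conditions: KOH, MeOH–H2O, 65 °C; CO2 to pH 9, evaporate; MeI, DMF, 0 °C to rt
Reagents that add atoms: potassium hydroxide, [K+].[OH-]; iodomethane, CI
Why: Saponification of the γ-lactone and SN2 methylation of the carboxylate under non-acidic conditions give the open hydroxy ester, which is used at once because acid or strong base would close the lactone again, while the hindered C19 ester is not saponified.

Step 18
Reactants: 34 hydroxy dimethyl ester
Product: 35 aldehyde allylsilane (key precursor)
Conditions: Dess–Martin periodinane, NaHCO3, CH2Cl2, 0 °C to rt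
Reagents that add atoms: none
Why: Dess–Martin oxidation converts the primary alcohol into the C6' aldehyde under buffered neutral conditions that neither epimerise C5' nor protodesilylate the allylsilane.

Step 19
Reactants: 35 aldehyde allylsilane
Product: 37 C6' carbinol with the nine-membered ring closed, via difluoroboryl ether 36 (not isolated)
Conditions: BF3·OEt2 (1.5 equiv), 2,6-di-tert-butyl-4-methylpyridine, CH2Cl2, −78 °C, 35 added over 8 h to a final 1 mM; aq NaHCO3
Reagents that add atoms: none
Why: Proposed new method: BF3 activates the C6' aldehyde, the CH2 terminus of the allylsilane attacks it through an open transition state (SE2' course), and the β-silyl cation loses silicon as Me3SiF, so the double bond ends as C8'=CH2 and the oxygen as a difluoroboryl ether that is hydrolysed on work-up. The closest known reaction type is the intramolecular Hosomi–Sakurai allylation of aldehydes, established for five- to eight-membered carbocycles but not for a nine-membered one. The nine-membered ring (C1'–C9') closes by a 9-exo-trig attack on the carbonyl carbon, C7' and C8' both becoming ring atoms and the methylene staying exocyclic. The new stereocentre C6' is set by the fold that the ring-forming transition state imposes on the aldehyde face; it is drawn as one epimer and is irrelevant because the oxygen is removed in steps 20 and 21. The step needs the allylsilane, not the C13=C14 olefin or the C8=C17 methylene, to be the nucleophile and needs ring closure to outrun oligomerisation; the β-silicon effect makes the allylsilane far more nucleophilic, slow addition at high dilution favours cyclisation, and the chain ends are held close by the trans-cyclobutane and the cyclohexene, whose C4', C5', C1' and C9' centres are already fixed. The hindered pyridine base removes adventitious acid that would protodesilylate the allylsilane.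

Step 20
Reactants: 37 C6' carbinol
Product: 38 O-phenyl thionocarbonate
Conditions: PhOC(S)Cl, pyridine, DMAP (cat.), CH2Cl2, rt
Reagents that add atoms: O-phenyl chlorothionoformate, S=C(Cl)Oc1ccccc1
Why: Thionocarbonate formation by acylation under pyridine catalysis avoids an alkoxide, which would attack the neighbouring C12' ester and lactonise.

Step 21
Reactants: 38 O-phenyl thionocarbonate
Product: 39 dimethyl ester of the target
Conditions: Bu3SnH, AIBN (cat.), toluene, 100 °C
Reagents that add atoms: none
Why: In this Barton–McCombie deoxygenation the stannyl radical adds to C=S, the C6'–O bond fragments and the secondary radical is reduced by Bu3SnH faster than it can add to the nearby alkenes, which removes the C6' stereocentre.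

Step 22
Reactants: 39 dimethyl ester of the target
Product: 41 CNP0330729.1, via disodium dicarboxylate 40 (not isolated)
Conditions: NaSEt, DMF, 100 °C; then 1 M HCl, 0 °C
Reagents that add atoms: none
Why: Ester dealkylation by thiolate (SN2 at the methyl groups) should cleave both hindered methyl esters, which resist attack at the acyl carbon, and acidification liberates the diacid without touching the three alkenes or any stereocentre.

**Compound list**

1 | trans-communic acid, (12E)-labda-8(17),12,14-trien-19-oic acid, (4S,5R,9S,10R) | C=C/C(C)=C/C[C@H]1C(=C)CC[C@@H]2[C@]1(C)CCC[C@]2(C)C(=O)O | starting material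
2 | methyl trans-communate (methyl ester of 1) | C=C/C(C)=C/C[C@H]1C(=C)CC[C@@H]2[C@]1(C)CCC[C@]2(C)C(=O)OC | intermediate
3 | methyl 12,13-dihydroxylabda-8(17),14-dien-19-oate, syn diol, both face isomers (C12 and C13 not drawn) | C=CC(C)(O)C(O)C[C@H]1C(=C)CC[C@@H]2[C@]1(C)CCC[C@]2(C)C(=O)OC | intermediate
4 | methyl 12-oxo-13,14,15,16-tetranorlabd-8(17)-en-19-oate (C12 formyl on C11H2 at C9) | O=CC[C@H]1C(=C)CC[C@@H]2[C@]1(C)CCC[C@]2(C)C(=O)OC | intermediate
5 | 3-(triphenylphosphoranylidene)butan-2-one | CC(=O)C(C)=P(c1ccccc1)(c1ccccc1)c1ccccc1 | starting material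
6 | methyl (12E)-14-oxolabda-8(17),12-dien-19-oate (C11 trans to the carbonyl) | CC(=O)/C(C)=C/C[C@H]1C(=C)CC[C@@H]2[C@]1(C)CCC[C@]2(C)C(=O)OC | intermediate
7 | methyl (12E)-14-(tert-butyldimethylsilyloxy)labda-8(17),12,14-trien-19-oate | C=C(O[Si](C)(C)C(C)(C)C)/C(C)=C/C[C@H]1C(=C)CC[C@@H]2[C@]1(C)CCC[C@]2(C)C(=O)OC | intermediate
8 | (5S)-5-[(1S,2R,5S)-2-isopropyl-5-methylcyclohexyloxy]furan-2(5H)-one (d-menthyl acetal of 5-hydroxybutenolide) | O=C1O[C@H](O[C@H]2C[C@@H](C)CC[C@@H]2C(C)C)C=C1 | starting material
9 | Diels–Alder adduct: cis-fused γ-lactone acetal on the cyclohexene, lactone carbonyl C12' on C4', menthyloxy acetal carbon C6' (S) on C5', C11 on C12 cis to the lactone, menthyloxy trans to the cyclohexene, C13(Me)=C14(OTBS) | O=C1O[C@H](O[C@H]5C[C@@H](C)CC[C@@H]5C(C)C)[C@H]2CC(O[Si](C)(C)C(C)(C)C)=C(C)[C@@H](C[C@H]3C(=C)CC[C@@H]4[C@]3(C)CCC[C@]4(C)C(=O)OC)[C@@H]12 | intermediate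
10 | cesium enolate of 9 (O− on C14, C13=C14) | O=C1O[C@H](O[C@H]5C[C@@H](C)CC[C@@H]5C(C)C)[C@H]2CC([O-])=C(C)[C@@H](C[C@H]3C(=C)CC[C@@H]4[C@]3(C)CCC[C@]4(C)C(=O)OC)[C@@H]12.[Cs+] | intermediate
11 | enol triflate: 9 with OSO2CF3 on C14 in place of OTBS | O=C1O[C@H](O[C@H]5C[C@@H](C)CC[C@@H]5C(C)C)[C@H]2CC(OS(=O)(=O)C(F)(F)F)=C(C)[C@@H](C[C@H]3C(=C)CC[C@@H]4[C@]3(C)CCC[C@]4(C)C(=O)OC)[C@@H]12 | intermediate
12 | cyclohexene lactone acetal: 11 with H on C14 | O=C1O[C@H](O[C@H]5C[C@@H](C)CC[C@@H]5C(C)C)[C@H]2CC=C(C)[C@@H](C[C@H]3C(=C)CC[C@@H]4[C@]3(C)CCC[C@]4(C)C(=O)OC)[C@@H]12 | intermediate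
13 | sodium carboxylate (C12' on C4') with cis C6' formyl on C5' | O=C[C@H]1CC=C(C)[C@@H](C[C@H]3C(=C)CC[C@@H]4[C@]3(C)CCC[C@]4(C)C(=O)OC)[C@H]1C(=O)[O-].[Na+] | intermediate
14 | sodium carboxylate (C12') with cis C6'H2OH on C5' | OC[C@H]1CC=C(C)[C@@H](C[C@H]3C(=C)CC[C@@H]4[C@]3(C)CCC[C@]4(C)C(=O)OC)[C@H]1C(=O)[O-].[Na+] | intermediate
15 | cis-fused γ-lactone, C12'(=O)–O–C6'H2 across C4' and C5', C11 on C12 cis to the lactone | O=C1OC[C@H]2CC=C(C)[C@@H](C[C@H]3C(=C)CC[C@@H]4[C@]3(C)CCC[C@]4(C)C(=O)OC)[C@@H]12 | intermediate
16 | (−)-caryophyllene oxide, (1R,4R,5R,9S)-4,5-epoxycaryophyll-8(13)-ene | C[C@@]12CC[C@@H]3[C@H](CC3(C)C)C(=C)CC[C@H]1O2 | starting material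
17 | ozonide of 16 (1,2,4-trioxolane spiro at C8, spiro configuration not defined) | C[C@@]12CC[C@@H]3[C@H](CC3(C)C)C4(CC[C@H]1O2)OCOO4 | intermediate
18 | kobusone (C8 ketone of 16) | C[C@@]12CC[C@@H]3[C@H](CC3(C)C)C(=O)CC[C@H]1O2 | intermediate
19 | lithium enolate of 18 (C7=C8, ring-cis) | C[C@@]12CC[C@@H]3[C@H](CC3(C)C)/C([O-])=C\C[C@H]1O2.[Li+] | intermediate
20 | trimethylsilyl enol ether of 18 (C7=C8, ring-cis) | C[C@@]12CC[C@@H]3[C@H](CC3(C)C)/C(O[Si](C)(C)C)=C\C[C@H]1O2 | intermediate
21 | ozonide of 20 (trioxolane across C7 and C8, new centres not defined) | C[C@@]12CC[C@@H]3[C@H](CC3(C)C)C4(O[Si](C)(C)C)OOC(O4)CC[C@H]1O2 | intermediate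
22 | epoxy aldehyde acid: C8 carboxylic acid on C9, 4,5-epoxide, C7 aldehyde | C[C@@]1(O[C@@H]1CCC=O)CC[C@@H]2[C@H](CC2(C)C)C(=O)O | intermediate
23 | (1S,2R)-3,3-dimethyl-2-(3-oxobutyl)cyclobutane-1-carboxylic acid (trans) | CC(=O)CC[C@@H]1[C@H](CC1(C)C)C(=O)O | intermediate
24 | methyl (1S,2R)-3,3-dimethyl-2-(3-oxobutyl)cyclobutane-1-carboxylate | CC(=O)CC[C@@H]1[C@H](CC1(C)C)C(=O)OC | intermediate
25 | methyl (1S,2R)-2-(2-acetoxyethyl)-3,3-dimethylcyclobutane-1-carboxylate | CC(=O)OCC[C@@H]1[C@H](CC1(C)C)C(=O)OC | intermediate
26 | (trimethylsilyl)methylmagnesium chloride | C[Si](C)(C)C[Mg]Cl | starting material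
27 | carbinol: HOCH2CH2 on C1' and C(OH)(CH2SiMe3)2 on C9' of the trans-cyclobutane | OCC[C@@H]1[C@H](CC1(C)C)C(O)(C[Si](C)(C)C)C[Si](C)(C)C | intermediate
28 | hydroxy allylsilane: HOCH2CH2 (C3', C2') on C1' (R), CH2=C(CH2SiMe3) on C9' (S), gem-dimethyl on C11' | OCC[C@@H]1[C@H](CC1(C)C)C(=C)C[Si](C)(C)C | intermediate
29 | methanesulfonate of 28 | CS(=O)(=O)OCC[C@@H]1[C@H](CC1(C)C)C(=C)C[Si](C)(C)C | intermediate
30 | iodide: ICH2CH2 on C1' (R), allylsilane on C9' (S) | ICC[C@@H]1[C@H](CC1(C)C)C(=C)C[Si](C)(C)C | intermediate
31 | lithium enolate of 15 (C4'=C12') | [Li+].[O-]C1=C2[C@H](C[C@H]3C(=C)CC[C@@H]4[C@]3(C)CCC[C@]4(C)C(=O)OC)C(C)=CC[C@@H]2CO1 | intermediate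
32 | alkylated lactone: 15 with the C3'–C2' chain to the cyclobutane on C4', trans to C11 and C6', cis ring fusion kept | O=C1OC[C@H]2CC=C(C)[C@@H](C[C@H]3C(=C)CC[C@@H]4[C@]3(C)CCC[C@]4(C)C(=O)OC)[C@@]12CC[C@@H]5[C@H](CC5(C)C)C(=C)C[Si](C)(C)C | intermediate
33 | potassium carboxylate (C12') with C6'H2OH, from opening of 32 | OC[C@H]1CC=C(C)[C@@H](C[C@H]2C(=C)CC[C@@H]3[C@]2(C)CCC[C@]3(C)C(=O)OC)[C@]1(C(=O)[O-])CC[C@@H]1[C@H](CC1(C)C)C(=C)C[Si](C)(C)C.[K+] | intermediate
34 | hydroxy dimethyl ester: C12' methyl ester on C4', C6'H2OH on C5' | OC[C@H]1CC=C(C)[C@@H](C[C@H]2C(=C)CC[C@@H]3[C@]2(C)CCC[C@]3(C)C(=O)OC)[C@]1(C(=O)OC)CC[C@@H]1[C@H](CC1(C)C)C(=C)C[Si](C)(C)C | intermediate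
35 | aldehyde allylsilane (key precursor): C6' formyl on C5', C12' and C19 methyl esters, allylsilane on C9' | O=C[C@H]1CC=C(C)[C@@H](C[C@H]2C(=C)CC[C@@H]3[C@]2(C)CCC[C@]3(C)C(=O)OC)[C@]1(C(=O)OC)CC[C@@H]1[C@H](CC1(C)C)C(=C)C[Si](C)(C)C | intermediate
36 | O-difluoroboryl ether of 37 | C=C1C[C@H](OB(F)F)[C@H]2CC=C(C)[C@@H](C[C@H]3C(=C)CC[C@@H]4[C@]3(C)CCC[C@]4(C)C(=O)OC)[C@]2(C(=O)OC)CC[C@@H]2[C@@H]1CC2(C)C | intermediate
37 | C6' carbinol with the complete skeleton (nine-membered ring closed, C8'=CH2), dimethyl ester, C6' drawn as one epimer | C=C1C[C@H](O)[C@H]2CC=C(C)[C@@H](C[C@H]3C(=C)CC[C@@H]4[C@]3(C)CCC[C@]4(C)C(=O)OC)[C@]2(C(=O)OC)CC[C@@H]2[C@@H]1CC2(C)C | intermediate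
38 | O-phenyl thionocarbonate of 37 | C=C1C[C@H](OC(=S)Oc5ccccc5)[C@H]2CC=C(C)[C@@H](C[C@H]3C(=C)CC[C@@H]4[C@]3(C)CCC[C@]4(C)C(=O)OC)[C@]2(C(=O)OC)CC[C@@H]2[C@@H]1CC2(C)C | intermediate
39 | dimethyl ester of the target | C=C1CC[C@H]2CC=C(C)[C@@H](C[C@H]3C(=C)CC[C@@H]4[C@]3(C)CCC[C@]4(C)C(=O)OC)[C@]2(C(=O)OC)CC[C@@H]2[C@@H]1CC2(C)C | intermediate
40 | disodium dicarboxylate of the target | C=C1CC[C@H]2CC=C(C)[C@@H](C[C@H]3C(=C)CC[C@@H]4[C@]3(C)CCC[C@]4(C)C(=O)[O-])[C@]2(C(=O)[O-])CC[C@@H]2[C@@H]1CC2(C)C.[Na+].[Na+] | intermediate
41 | CNP0330729.1 (diacid) | C=C1CC[C@H]2CC=C(C)[C@@H](C[C@H]3C(=C)CC[C@@H]4[C@]3(C)CCC[C@]4(C)C(=O)O)[C@]2(C(=O)O)CC[C@@H]2[C@@H]1CC2(C)C | target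

**Step count and risks**

Total step count: 22. Longest linear sequence: 15 steps (steps 1 to 8 and 16 to 22); the cyclobutane branch (steps 9 to 15, then 16 to 22) runs to 14.

Steps most likely to fail:

Step 19. Intermolecular allylation (oligomerisation) or protodesilylation may outrun the strained nine-membered closure. The fallback sets out from 35: bromodesilylation of the allylsilane with N-bromosuccinimide (CH2Cl2, propylene oxide, −78 °C) should give the allylic bromide aldehyde F1. Slow addition of F1 to CrCl2 (divalent chromium) in THF at high dilution then forms the same C6'–C7' bond by an intramolecular Nozaki–Hiyama allylation, a chromium-mediated ring closure known for medium and large carbocycles. Because both termini of the 2-substituted allyl unit are CH2 groups, the product is the same carbinol, and the fallback comes back to the route at 37.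

Step 16. The flanked ring-fusion enolate may be alkylated too slowly, so that proton transfer and elimination of HI from 30 take over. The fallback sets out from 28: Dess–Martin oxidation gives the cyclobutane aldehyde F2. Aldol addition of lithium enolate 31 to F2 at −78 °C is much faster than SN2 alkylation and has the same facial preference at C4'; it gives the β-hydroxy lactone F3 (either C3' epimer). Acylation with PhOC(S)Cl and pyridine gives the thionocarbonate F4, and Barton–McCombie reduction (Bu3SnH, AIBN, toluene, 100 °C) removes the C3' hydroxyl and comes back to the route at 32.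

Step 5. Cycloaddition of the trisubstituted diene may be slow at the temperature the silyl enol ether tolerates, so that desilylation and decomposition of the diene compete, or the endo preference may be eroded. The fallback sets out from 2: the parent triene itself is combined with 8 in a Diels–Alder reaction under high pressure (about 12 kbar, CH2Cl2, rt), which should give 12 directly, so that steps 2 to 4, 6 and 7 fall away. Without the directing silyloxy group the regioisomeric adduct has to be removed by chromatography. The fallback comes back to the route at 12 and makes no compound outside the list (none F0).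

Further compounds
F1 | step 19 | allylic bromide aldehyde: 35 with CH2Br in place of CH2SiMe3 | O=C[C@H]1CC=C(C)[C@@H](C[C@H]2C(=C)CC[C@@H]3[C@]2(C)CCC[C@]3(C)C(=O)OC)[C@]1(C(=O)OC)CC[C@@H]1[C@H](CC1(C)C)C(=C)CBr
F2 | step 16 | cyclobutane aldehyde: 28 oxidised at C3' | O=CC[C@@H]1[C@H](CC1(C)C)C(=C)C[Si](C)(C)C
F3 | step 16 | β-hydroxy lactone: aldol adduct of 31 and F2, C3' carbinol (either epimer) on C4' | O=C1OC[C@H]2CC=C(C)[C@@H](C[C@H]3C(=C)CC[C@@H]4[C@]3(C)CCC[C@]4(C)C(=O)OC)[C@@]12C(O)C[C@@H]5[C@H](CC5(C)C)C(=C)C[Si](C)(C)C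
F4 | step 16 | O-phenyl thionocarbonate of F3 | O=C1OC[C@H]2CC=C(C)[C@@H](C[C@H]3C(=C)CC[C@@H]4[C@]3(C)CCC[C@]4(C)C(=O)OC)[C@@]12C(OC(=S)Oc6ccccc6)C[C@@H]5[C@H](CC5(C)C)C(=C)C[Si](C)(C)C
F0 | step 5 | none | none
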